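**Retrosynthetic overview**

1. Target 20 ⇐ hexabenzyl ether 19 (global hydrogenolysis) ⇐ spiro keto-γ-lactone 16 + 4-benzyloxyphenyl Grignard reagent: the hemiketal carbon C-2' is a lactone carbonyl that has taken up the aryl group.
2. 16 ⇐ planar, achiral coumestan 14 (numbering O-5, C-6 lactone carbonyl, C-6a, C-6b, O-11, C-11a, C-11b) by enantioselective epoxidation of C-6a=C-11a and 1,2-shift of C-6 from C-6a to C-11a. The six-membered pyranone (O-5, C-6, C-6a, C-11a, C-11b, C-4a) contracts to the five-membered lactone, and C-6a leaves that ring as the C-3 ketone.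
3. Enabling feature: the spiro carbon carries the ether oxygen O-1 and lies between the C-3 ketone and C-2' (ester oxidation level). This 2-aryloxy-1,3-dicarbonyl array is the product pattern of an acyl shift in an α,β-epoxy lactone; read backwards it puts C-3, the spiro carbon and C-2' into one coumarin ring whose C-3/C-4 bond is the furan double bond of a coumestan.
4. 14 ⇐ lactonisation of biaryl ester 13 ⇐ Negishi coupling of benzofuran ester 11 (from 3,5-bis(benzyloxy)phenol and methyl propiolate) with 8-iodoflavonol 7 (from kaempferol).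
5. Ring order: γ-pyrone of the flavonol (bought in with kaempferol) → benzofuran (step 6) → lactone pyranone (step 8) → contraction to spiro γ-lactone/benzofuranone (step 9) → cyclic hemiketal (step 10).

Key step: step 9

Remark: the hemiketal carbon C-2' epimerises by ring–chain tautomerism, so its (R) configuration (OH cis to the C-3 carbonyl, aryl cis to O-1) is taken to be the thermodynamically preferred one; only the spiro carbon has to be set by asymmetric synthesis.

**Route**

Step 1
Reactants: 1 kaempferol
Product: 2 kaempferol 3,5,7,4'-tetraacetate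
Conditions: Ac2O, pyridine, DMAP (cat.), rt
Reagents that add atoms: acetic anhydride, CC(=O)OC(C)=O
Why: Exhaustive O-acetylation (nucleophilic acyl substitution, DMAP catalysis) masks all four hydroxyls, the chelated 5-OH included.

Step 2
Reactants: 2 kaempferol 3,5,7,4'-tetraacetate
Product: 3 kaempferol 3,5,4'-triacetate (free 7-OH)
Conditions: PhSH (1.2 equiv), imidazole (0.3 equiv), NMP, 0 °C
Reagents that add atoms: none
Why: Chemoselective thiolysis of the most activated aryl ester: the 7-acetate, para to the C-4 carbonyl, has the best phenoxide leaving group, a known regioselective 7-O-deacylation of flavonoid peracetates.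

Step 3
Reactants: 3 kaempferol 3,5,4'-triacetate
Product: 4 7-O-methoxymethylkaempferol 3,5,4'-triacetate
Conditions: MOMCl, i-Pr2NEt, CH2Cl2, 0 °C → rt
Reagents that add atoms: chloromethyl methyl ether, COCCl
Why: Williamson-type O-alkylation of the free 7-OH with the reactive chloromethyl ether under a hindered amine base, which leaves the acetates in place.

Step 4
Reactants: 4 7-O-methoxymethylkaempferol 3,5,4'-triacetate
Product: 6 3,5,4'-tri-O-benzyl-7-O-methoxymethylkaempferol, via triol 5 (not isolated)
Conditions: K2CO3, MeOH, rt; concentrate; then BnBr, K2CO3, DMF, 80 °C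
Reagents that add atoms: benzyl bromide, BrCc1ccccc1
Why: Methanolysis of the three acetates (transesterification) followed by Williamson benzylation in DMF at elevated temperature, which also alkylates the chelated 5-OH; the MOM ether is stable to base.

Step 5
Reactants: 6 3,5,4'-tri-O-benzyl-7-O-methoxymethylkaempferol
Product: 7 3,5,4'-tri-O-benzyl-8-iodo-7-O-methoxymethylkaempferol
Conditions: NIS, TFA (10 mol %), MeCN, 0 °C → rt
Reagents that add atoms: N-iodosuccinimide, O=C1CCC(=O)N1I
Why: Electrophilic aromatic iodination: with O-5 alkylated, C-8 (between O-1 and the 7-OMOM group) is the most nucleophilic ring position of a 5,7-dialkoxyflavone.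

Step 6
Reactants: 8 3,5-bis(benzyloxy)phenol; 9 methyl propiolate
Product: 11 methyl 4,6-bis(benzyloxy)benzofuran-3-carboxylate, via aryloxyacrylate 10 (not isolated)
Conditions: PPh3 (10 mol %), PhH, rt; then Pd(OAc)2 (5 mol %), CF3CO2Ag (2 equiv), 110 °C
Reagents that add atoms: none
Why: Phosphine-catalysed oxa-Michael addition of the phenol to the propiolate gives the (E)-aryloxyacrylate, and Pd(II)-catalysed dehydrogenative cyclisation (oxidative Heck-type C–H/C–H coupling) onto one of the two equivalent ortho positions closes the furan ring.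

Step 7
Reactants: 11 methyl 4,6-bis(benzyloxy)benzofuran-3-carboxylate; 7 3,5,4'-tri-O-benzyl-8-iodo-7-O-methoxymethylkaempferol
Product: 13 methyl 4,6-bis(benzyloxy)-2-[3,5-bis(benzyloxy)-2-(4-benzyloxyphenyl)-7-(methoxymethoxy)-4-oxo-4H-chromen-8-yl]benzofuran-3-carboxylate, via benzofuranylzinc chloride 12 (not isolated)
Conditions: TMPZnCl·LiCl (1.3 equiv), THF, 25–40 °C; then 7, Pd2(dba)3 (2.5 mol %), SPhos (10 mol %), THF, 60 °C
Reagents that add atoms: none
Why: Directed zincation of the most acidic C–H (C-2, next to the ring oxygen and β to the ester) with a zinc amide that tolerates the ester, then Negishi coupling, in which a bulky biarylphosphine ligand permits reaction of the di-ortho-substituted aryl iodide.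

Step 8
Reactants: 13 biaryl methyl ester
Product: 14 flavonol-fused coumestan: 7,9-bis(benzyloxy)-6H-benzofuro[3,2-c]chromen-6-one whose chromenone benzo ring is the A ring of 3,5,4'-tri-O-benzylkaempferol (O-5 = flavonol O-7, C-11b = flavonol C-8)
Conditions: TsOH·H2O (20 mol %), MeOH–PhMe, 65 °C; then PhMe, 110 °C (MeOH distilled off)
Reagents that add atoms: none
Why: Acid-catalysed acetal exchange frees the 7-OH, which lactonises onto the neighbouring methyl ester (6-exo-trig acyl substitution) on removal of methanol to give the planar coumestan.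

Step 9
Reactants: 14 flavonol-fused coumestan
Product: 16 (S)-spiro keto-lactone: 4,6-bis(benzyloxy)benzofuran-3(2H)-one joined through C-2 to C-3 of a benzofuran-2(3H)-one that is fused to the flavonol A ring (lactone O = flavonol O-7, spiro carbon on C-8), via epoxide 15 (not isolated)
Conditions: (salen)Mn(III)Cl [N,N'-bis(3,5-di-tert-butylsalicylidene)-trans-1,2-cyclohexanediamine complex] (10 mol %, the antipode that gives the (6aS,11aS)-epoxide), PhIO (1.5 equiv), 4-phenylpyridine N-oxide (0.3 equiv), CH2Cl2, 4 Å MS, −20 °C; then BF3·OEt2 (20 mol %), −78 → −20 °C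
Reagents that add atoms: iodosylbenzene, O=Ic1ccccc1
Why: Proposed new method: the chiral Mn(V)-oxo species should transfer oxygen to the enol-ether bond C-6a=C-11a of the planar, achiral coumestan (the HOMO of a trialkoxybenzofuran, whereas flavonol C-2=C-3 lies in the electron-poor γ-pyrone) to give the labile α,β-epoxy lactone 15; BF3 then opens C-11a–O to a cation stabilised by O-11 and the flavonol A ring, and the lactone carbonyl C-6 migrates from C-6a to C-11a while C-6a–O becomes the C-3 ketone. The closest known reaction types are the Mn(salen)-catalysed enantioselective epoxidation of isoflavones and 2,2-disubstituted chromenes (Jacobsen–Katsuki epoxidation) and the BF3-induced House–Meinwald 1,2-acyl shift of α,β-epoxy ketones with ring contraction (isophorone oxide to 2-formylcyclopentanone); neither has been run on a coumestan. Ring formation: the epoxide closes by [2+1] oxygen-atom transfer, and the five-membered lactone (C-11a, C-6, O-5, C-4a, C-11b) arises from the six-membered pyranone by the 1,2-shift that expels C-6a from the ring, so no separate cyclisation is needed. The spiro carbon is the only new stereocentre: the catalyst selects the face of oxygen transfer (the enantiomer chosen is the one that attacks the Si,Si face, giving the (6aS,11aS)-epoxide), and migration of C-6 anti to the departing epoxide oxygen then gives (S). Regioselectivity rests on the substrate: the C-11a cation is favoured over a C-6a cation that would sit α to the lactone carbonyl, and of the two groups on C-6a only C-6 can migrate because the aryl carbon C-6b is held in the furan ring.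

Step 10
Reactants: 16 (S)-spiro keto-lactone; 17 1-(benzyloxy)-4-bromobenzene
Product: 19 hexa-O-benzyl ether of the target ((S)-spiro carbon; (R)-hemiketal carbon), via arylmagnesium bromide 18 (not isolated)
Conditions: 17, Mg, THF, rt; then 16 (18 in 1.2 equiv), THF, −78 °C; aq. NH4Cl at −78 °C
Reagents that add atoms: none
Why: 1,2-Addition of the aryl Grignard reagent to the lactone carbonyl, the most electrophilic of the three carbonyls (strained aryl ester activated by the α-oxygen and α-ketone, whereas the C-3 ketone and the γ-pyrone are vinylogous esters), gives the cyclic hemiketal, whose carbon equilibrates to the (R) epimer with OH cis to C-3.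

Step 11
Reactants: 19 hexa-O-benzyl ether of the target
Product: 20 target, (S)-spiro carbon and (R)-hemiketal carbon
Conditions: H2 (1 atm), 10% Pd/C, EtOAc–THF, rt
Reagents that add atoms: none
Why: Hydrogenolysis of the six benzyl ethers over palladium under neutral conditions, which touch neither the spiro centre nor the hemiketal.

**Compound list**

1 | kaempferol | O=c1c(O)c(-c2ccc(O)cc2)oc2cc(O)cc(O)c12 | starting material
2 | kaempferol 3,5,7,4'-tetraacetate | O=c1c(OC(C)=O)c(-c2ccc(OC(C)=O)cc2)oc2cc(OC(C)=O)cc(OC(C)=O)c12 | intermediate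
3 | kaempferol 3,5,4'-triacetate (free 7-OH) | O=c1c(OC(C)=O)c(-c2ccc(OC(C)=O)cc2)oc2cc(O)cc(OC(C)=O)c12 | intermediate
4 | 7-O-methoxymethylkaempferol 3,5,4'-triacetate | O=c1c(OC(C)=O)c(-c2ccc(OC(C)=O)cc2)oc2cc(OCOC)cc(OC(C)=O)c12 | intermediate
5 | 7-O-methoxymethylkaempferol (triol, not isolated) | O=c1c(O)c(-c2ccc(O)cc2)oc2cc(OCOC)cc(O)c12 | intermediate
6 | 3,5,4'-tri-O-benzyl-7-O-methoxymethylkaempferol | O=c1c(OCc2ccccc2)c(-c2ccc(OCc3ccccc3)cc2)oc2cc(OCOC)cc(OCc3ccccc3)c12 | intermediate
7 | 3,5,4'-tri-O-benzyl-8-iodo-7-O-methoxymethylkaempferol | O=c1c(OCc2ccccc2)c(-c2ccc(OCc3ccccc3)cc2)oc2c(I)c(OCOC)cc(OCc3ccccc3)c12 | intermediate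
8 | 3,5-bis(benzyloxy)phenol | Oc1cc(OCc2ccccc2)cc(OCc2ccccc2)c1 | starting material
9 | methyl propiolate | C#CC(=O)OC | starting material
10 | methyl (E)-3-[3,5-bis(benzyloxy)phenoxy]acrylate (not isolated) | COC(=O)/C=C/Oc1cc(OCc2ccccc2)cc(OCc2ccccc2)c1 | intermediate
11 | methyl 4,6-bis(benzyloxy)benzofuran-3-carboxylate | COC(=O)c1coc2cc(OCc3ccccc3)cc(OCc3ccccc3)c12 | intermediate
12 | [4,6-bis(benzyloxy)-3-(methoxycarbonyl)benzofuran-2-yl]zinc chloride (not isolated) | COC(=O)c1c([Zn]Cl)oc2cc(OCc3ccccc3)cc(OCc3ccccc3)c12 | intermediate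
13 | methyl 4,6-bis(benzyloxy)-2-[3,5-bis(benzyloxy)-2-(4-benzyloxyphenyl)-7-(methoxymethoxy)-4-oxo-4H-chromen-8-yl]benzofuran-3-carboxylate | O=c1c(OCc2ccccc2)c(-c2ccc(OCc3ccccc3)cc2)oc2c(-c3oc4cc(OCc5ccccc5)cc(OCc5ccccc5)c4c3C(=O)OC)c(OCOC)cc(OCc3ccccc3)c12 | intermediate
14 | flavonol-fused coumestan (7,9-bis(benzyloxy)-6H-benzofuro[3,2-c]chromen-6-one fused through O-5/C-11b to O-7/C-8 of 3,5,4'-tri-O-benzylkaempferol) | O=c1c(OCc2ccccc2)c(-c2ccc(OCc3ccccc3)cc2)oc2c3c4oc5cc(OCc6ccccc6)cc(OCc6ccccc6)c5c4c(=O)oc3cc(OCc3ccccc3)c12 | intermediate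
15 | (6aS,11aS)-6a,11a-epoxide of 14 (oxygen on the Si,Si face; not isolated) | O=c1c(OCc2ccccc2)c(-c2ccc(OCc3ccccc3)cc2)oc2c3[C@@]45Oc6cc(OCc7ccccc7)cc(OCc7ccccc7)c6[C@@]4(O5)C(=O)Oc3cc(OCc3ccccc3)c12 | intermediate
16 | (S)-spiro keto-lactone (penta-O-benzyl) | O=C1c2c(OCc3ccccc3)cc(OCc3ccccc3)cc2O[C@@]12c1c(cc(OCc3ccccc3)c3c(=O)c(OCc4ccccc4)c(-c4ccc(OCc5ccccc5)cc4)oc13)OC2=O | intermediate
17 | 1-(benzyloxy)-4-bromobenzene | Brc1ccc(OCc2ccccc2)cc1 | starting material
18 | 4-(benzyloxy)phenylmagnesium bromide (not isolated) | Br[Mg]c1ccc(OCc2ccccc2)cc1 | intermediate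
19 | hexa-O-benzyl ether of the target, (S)-spiro carbon and (R)-hemiketal carbon | O=C1c2c(OCc3ccccc3)cc(OCc3ccccc3)cc2O[C@@]12c1c(cc(OCc3ccccc3)c3c(=O)c(OCc4ccccc4)c(-c4ccc(OCc5ccccc5)cc4)oc13)O[C@]2(O)c1ccc(OCc2ccccc2)cc1 | intermediate
20 | CNP0283000.1, (S)-spiro carbon and (R)-hemiketal carbon | O=C1c2c(O)cc(O)cc2O[C@@]12c1c(cc(O)c3c(=O)c(O)c(-c4ccc(O)cc4)oc13)O[C@]2(O)c1ccc(O)cc1 | target

**Step count and risks**

Total steps: 11. Longest linear sequence: 10 (steps 1–5 and 7–11; step 6 is the side branch).

Steps most likely to fail: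

1. Step 9 (proposed new method). The catalyst may discriminate poorly between the faces of a flat tetrasubstituted alkene flanked by aryl rings on both sides. The oxidant may also attack flavonol C-2=C-3. Configuration may be lost if the epoxide opens at C-6a–O to the quinone-methide valence isomer before the acyl shift. Fallback with known reaction types, setting out from 14: dimethyldioxirane (acetone–CH2Cl2, 0 °C; the dioxirane epoxidation of benzofurans and of chromone-type double bonds is established) should give the epoxide 15 together with its enantiomer, the (6aR,11aR)-epoxide F1. BF3·OEt2 at −78 °C (House–Meinwald acyl shift) should convert both into racemic spiro keto-lactone, i.e. 16 and the (R)-spiro keto-lactone F2. Preparative SFC on a polysaccharide chiral phase separates the two, and the route is rejoined at 16.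

2. Step 10. The Grignard reagent may attack the C-3 ketone or the γ-pyrone, add a second time to the ring-opened aryl ketone, or trigger retro-Claisen cleavage of the non-enolisable β-keto lactone. Fallback setting out from 16: aminolysis of the aryl lactone with Me(MeO)NH·HCl/i-PrMgCl (THF, −20 °C) should give the (S)-configured Weinreb amide F3 with a free 7-OH. Treatment with 18 (2.5 equiv, −40 → 0 °C) and cold aqueous NH4Cl should release the aryl ketone, which closes onto the 7-OH to the hemiketal. The route is rejoined at 19.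

3. Step 7. Transmetalation and reductive elimination may be slow in a coupling that builds a tri-ortho-substituted biaryl, and the zinc reagent may be lost by protodezincation. Fallback with reversed polarity, setting out from 7 and 11: Miyaura borylation of 7 (B2pin2, PdCl2(dppf), KOAc, dioxane, 90 °C) should give the 8-pinacolboronate F4. Magnesiation of 11 (TMPMgCl·LiCl, THF, −40 °C) and quench with 1,2-dibromotetrachloroethane should give the 2-bromobenzofuran ester F5. Suzuki–Miyaura coupling of F4 with F5 (Pd(OAc)2, SPhos, K3PO4, toluene–water, 90 °C) rejoins the route at 13.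

**Further compounds**

F1 | step 9 | (6aR,11aR)-6a,11a-epoxide, enantiomer of 15 | O=c1c(OCc2ccccc2)c(-c2ccc(OCc3ccccc3)cc2)oc2c3[C@]45Oc6cc(OCc7ccccc7)cc(OCc7ccccc7)c6[C@]4(O5)C(=O)Oc3cc(OCc3ccccc3)c12
F2 | step 9 | (R)-spiro keto-lactone, enantiomer of 16 | O=C1c2c(OCc3ccccc3)cc(OCc3ccccc3)cc2O[C@]12c1c(cc(OCc3ccccc3)c3c(=O)c(OCc4ccccc4)c(-c4ccc(OCc5ccccc5)cc4)oc13)OC2=O
F3 | step 10 | (S)-4,6-bis(benzyloxy)-2-[3,5-bis(benzyloxy)-2-(4-benzyloxyphenyl)-7-hydroxy-4-oxo-4H-chromen-8-yl]-N-methoxy-N-methyl-3-oxo-2,3-dihydrobenzofuran-2-carboxamide | O=C1c2c(OCc3ccccc3)cc(OCc3ccccc3)cc2O[C@@]1(C(=O)N(C)OC)c1c(O)cc(OCc2ccccc2)c2c(=O)c(OCc3ccccc3)c(-c3ccc(OCc4ccccc4)cc3)oc12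
F4 | step 7 | 3,5,4'-tri-O-benzyl-7-O-methoxymethylkaempferol-8-boronic acid pinacol ester | O=c1c(OCc2ccccc2)c(-c2ccc(OCc3ccccc3)cc2)oc2c(B3OC(C)(C)C(C)(C)O3)c(OCOC)cc(OCc3ccccc3)c12
F5 | step 7 | methyl 4,6-bis(benzyloxy)-2-bromobenzofuran-3-carboxylate | COC(=O)c1c(Br)oc2cc(OCc3ccccc3)cc(OCc3ccccc3)c12
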